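Retrosynthesis: first the ester C–O bond (caffeic acid set free); then, in one cut, the two cyclopentane bonds that tie the ring CH2–CH2 pair to the methyl-bearing quaternary carbon and to the allylic ring CH2; then the donor, the methyl ketone, the bridged lactone and the benzoate.
Enabling feature: in the methylidenecyclopentane the =CH2-bearing ring carbon lies between a ring CH2 and the quaternary carbon, so these four carbons are a trimethylenemethane unit, and the two remaining ring atoms are a bare ethylene unit.
Forward order: cyclohexene ring first (Birch reductive methylation of a benzoate), bridged γ-lactone, methyl ketone, trimethylenemethane donor, (3+2) cycloaddition closing the cyclopentane, desulfonylation, ester last.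
Stereochemistry: carbinol carbon by CBS reduction (reagent control); ring quaternary carbon by lactonisation of only the cis-hydroxy ester formed from the racemate; cyclopentane quaternary carbon in the cycloaddition under a chiral phosphoramidite on palladium.

Key step: step 7

Assumption: the sense of induction of the phosphoramidite at the new quaternary carbon cannot be assigned beforehand; the ligand used is whichever antipode gives the (S)-configured centre.

Step 1
Reactants: 1 methyl 3-methoxy-4-methylbenzoate
Product: 3 methyl 3-methoxy-1,4-dimethylcyclohexa-2,5-diene-1-carboxylate (racemic; both relative configurations), via potassium ester dienolate 2 (not isolated)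
Conditions: K (2.2 equiv), t-BuOH (1.0 equiv), NH3/THF, −78 °C; then MeI (3 equiv), −78 °C; NH4Cl
Reagents that add atoms: iodomethane CI
Why: Two-electron Birch reduction of the benzoate with one proton delivered para to the ester gives dienolate 2, which is C-methylated at the ester-bearing carbon to create the ring quaternary carbon (Birch reductive alkylation); neither sp3 centre needs control here, since the methyl-bearing CH becomes sp2 in step 2 and the quaternary carbon is sorted in step 3.

Step 2
Reactants: 3 methyl 3-methoxy-1,4-dimethylcyclohexa-2,5-diene-1-carboxylate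
Product: 5 methyl 1,4-dimethyl-5-oxocyclohex-3-ene-1-carboxylate (racemic), via unconjugated enone 4 (not isolated)
Conditions: 2 M HCl, THF, 23 °C then 50 °C
Reagents that add atoms: water O
Why: Acid hydrolysis of the enol ether gives the β,γ-unsaturated ketone 4, and the same acid moves the double bond into conjugation (enol ether hydrolysis and acid-catalysed alkene isomerisation), which is possible on one side only because the other α-carbon leads to the quaternary carbon.

Step 3
Reactants: 5 methyl 1,4-dimethyl-5-oxocyclohex-3-ene-1-carboxylate (racemic)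
Product: 7 (1S,5S)-1,4-dimethyl-6-oxabicyclo[3.2.1]oct-3-en-7-one, via cis-hydroxy ester 6 (not isolated)
Conditions: (R)-Me-CBS oxazaborolidine [(R)-1-methyl-3,3-diphenyltetrahydro-1H,3H-pyrrolo[1,2-c][1,3,2]oxazaborole] (0.2 equiv), BH3·SMe2 (0.7 equiv), THF, −20 °C; MeOH; then 1,8-diazabicyclo[5.4.0]undec-7-ene (0.2 equiv), toluene, 100 °C; chromatography (removes the open trans-hydroxy ester)
Reagents that add atoms: none
Why: Corey–Bakshi–Shibata reduction should fix the carbinol carbon as S in both enantiomers of 5 by reagent control (the 2-methylalkenyl carbon acting as the large group), and base-catalysed transesterification then closes the bridged γ-lactone only from the cis-hydroxy ester 6, so that the lactone carries one configuration at the quaternary carbon while the trans-hydroxy ester from (R)-5 stays open and is separated (divergent reaction of a racemate).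

Step 4
Reactants: 7 (1S,5S)-1,4-dimethyl-6-oxabicyclo[3.2.1]oct-3-en-7-one
Product: 9 1-[(1S,5S)-5-hydroxy-1,4-dimethylcyclohex-3-en-1-yl]ethan-1-one (in equilibrium with its bridged lactol), via lithium lactolate 8 (not isolated)
Conditions: MeLi (1.05 equiv), THF, −78 °C; NH4Cl at −78 °C
Reagents that add atoms: methyllithium [Li]C
Why: Addition of one equivalent of methyllithium to the lactone carbonyl gives lactolate 8, a tetrahedral intermediate that is stable at −78 °C and so cannot add a second equivalent, and protonation releases the methyl ketone (acyl substitution of a lactone by an organolithium) without touching either stereocentre.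

Step 5
Reactants: 9 1-[(1S,5S)-5-hydroxy-1,4-dimethylcyclohex-3-en-1-yl]ethan-1-one
Product: 10 1-[(1S,5S)-5-{[tert-butyl(dimethyl)silyl]oxy}-1,4-dimethylcyclohex-3-en-1-yl]ethan-1-one
Conditions: TBSCl (1.3 equiv), imidazole (2.5 equiv), DMF, 23 °C
Reagents that add atoms: tert-butyldimethylsilyl chloride CC(C)(C)[Si](C)(C)Cl
Why: Silylation (silyl ether protection) takes the unhindered secondary allylic hydroxyl of the open hydroxy ketone much faster than the tertiary lactol hydroxyl, so the lactol equilibrium drains into the open silyl ether.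

Step 6
Reactants: 10 1-[(1S,5S)-5-{[tert-butyl(dimethyl)silyl]oxy}-1,4-dimethylcyclohex-3-en-1-yl]ethan-1-one; 11 2-bromo-3-(trimethylsilyl)prop-1-ene
Product: 14 2-[(1S,5S)-5-{[tert-butyl(dimethyl)silyl]oxy}-1,4-dimethylcyclohex-3-en-1-yl]-3-[(trimethylsilyl)methyl]but-3-en-2-yl methyl carbonate (both carbinol epimers), via vinyllithium 12 (not isolated), via lithium alkoxide 13 (not isolated)
Conditions: 11 (1.5 equiv), t-BuLi (3.0 equiv), Et2O, −78 °C; then 10, THF, −78 °C; then ClCO2Me (2 equiv), −78 → 23 °C
Reagents that add atoms: methyl chloroformate COC(=O)Cl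
Why: Bromine–lithium exchange gives vinyllithium 12, a weakly basic sp2 carbanion that should add to the methyl ketone (1,2-addition of an organolithium) faster than it deprotonates it, and the tertiary alkoxide 13 is acylated in the flask to the allylic carbonate; the new carbinol carbon forms unselectively, which is harmless because it becomes planar in step 7.

Step 7
Reactants: 14 2-[(1S,5S)-5-{[tert-butyl(dimethyl)silyl]oxy}-1,4-dimethylcyclohex-3-en-1-yl]-3-[(trimethylsilyl)methyl]but-3-en-2-yl methyl carbonate; 15 phenyl vinyl sulfone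
Product: 16 tert-butyl({(1S,5S)-2,5-dimethyl-5-[(1S)-1-methyl-2-methylidene-4-(phenylsulfonyl)cyclopentyl]cyclohex-2-en-1-yl}oxy)dimethylsilane (both epimers at the sulfonyl carbon)
Conditions: Pd(dba)2 (5 mol %), (1,1'-binaphthalene-2,2'-diyl) N,N-bis(1-phenylethyl)phosphoramidite (10 mol %; diastereomer with the axis unlike both benzylic centres, as the enantiomer that delivers the S cyclopentane quaternary carbon), 15 (1.5 equiv), toluene, 23 → 50 °C
Reagents that add atoms: none
Why: Proposed new method: zerovalent palladium ionises the tertiary allylic carbonate of 14 with loss of CO2, the freed methoxide removes the trimethylsilyl group, and the zwitterionic trimethylenemethane–palladium complex, with palladium on the unsubstituted allyl part and the charge on the terminus that bears the methyl group and the cyclohexenyl ring, adds through that terminus to the CH2 end of 15, after which the α-sulfonyl carbanion closes on a CH2 terminus of the π-allyl cation. The closest known reaction type is the palladium-catalysed trimethylenemethane (3+2) cycloaddition of alkyl-substituted 2-(silylmethyl)allyl esters with vinyl sulfones and enones, in which the substituted terminus bonds first; new here are a fully substituted donor terminus flanked by a quaternary carbon and the demand that a chiral ligand fixes its configuration. The cyclopentane closes stepwise, by intermolecular conjugate addition and then intramolecular allylic alkylation to a five-membered ring (5-exo with respect to the σ-allyl form), which leaves the methylidene group exocyclic. The new quaternary centre is set in the conjugate addition on the face of the planar terminus opposite palladium, and since the two arms of the cyclohexene differ only at remote atoms the substrate offers little bias, so the phosphoramidite, which must tell the methyl group from the tert-alkyl ring residue on that terminus, is the controlling element; the sulfonyl-bearing carbon forms unselectively and is erased in step 8. The step needs regioselectivity for bond formation at the substituted terminus (attack through a CH2 terminus would end in an isopropylidene-type isomer), which the preference of palladium for the less substituted allyl unit should secure, and chemoselective ionisation of the carbonate beside the allylic silyl ether, which is no leaving group for palladium.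

Step 8
Reactants: 16 tert-butyl({(1S,5S)-2,5-dimethyl-5-[(1S)-1-methyl-2-methylidene-4-(phenylsulfonyl)cyclopentyl]cyclohex-2-en-1-yl}oxy)dimethylsilane
Product: 17 tert-butyl({(1S,5S)-2,5-dimethyl-5-[(1S)-1-methyl-2-methylidenecyclopentyl]cyclohex-2-en-1-yl}oxy)dimethylsilane
Conditions: Na(Hg) (6 % Na), Na2HPO4, MeOH/THF, −20 → 0 °C
Reagents that add atoms: none
Why: Sodium amalgam in buffered methanol cleaves the alkyl–sulfonyl bond by electron transfer and protonation (reductive desulfonylation), which erases the stereocentre at that carbon and spares the isolated alkenes and the silyl ether.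

Step 9
Reactants: 17 tert-butyl({(1S,5S)-2,5-dimethyl-5-[(1S)-1-methyl-2-methylidenecyclopentyl]cyclohex-2-en-1-yl}oxy)dimethylsilane
Product: 18 (1S,5S)-2,5-dimethyl-5-[(1S)-1-methyl-2-methylidenecyclopentyl]cyclohex-2-en-1-ol
Conditions: Bu4NF, THF, 23 °C; NH4Cl
Reagents that add atoms: none
Why: Fluoride attacks silicon and frees the allylic alcohol (desilylation) with no change at carbon, so all three stereocentres are retained.

Step 10
Reactants: 19 caffeic acid
Product: 21 (2E)-3-[3,4-bis(tert-butyldimethylsilyloxy)phenyl]prop-2-enoic acid, via tris-silyl caffeate 20 (not isolated)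
Conditions: TBSCl (3.3 equiv), imidazole (7 equiv), DMF, 23 °C; then AcOH/THF/H2O, 23 °C
Reagents that add atoms: tert-butyldimethylsilyl chloride CC(C)(C)[Si](C)(C)Cl
Why: Exhaustive silylation followed by mild aqueous acid, which hydrolyses only the far more labile silyl ester, leaves both phenols masked and the acid free (silyl protection), and the (E)-alkene is not touched.

Step 11
Reactants: 18 (1S,5S)-2,5-dimethyl-5-[(1S)-1-methyl-2-methylidenecyclopentyl]cyclohex-2-en-1-ol; 21 (2E)-3-[3,4-bis(tert-butyldimethylsilyloxy)phenyl]prop-2-enoic acid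
Product: 22 (1S,5S)-2,5-dimethyl-5-[(1S)-1-methyl-2-methylidenecyclopentyl]cyclohex-2-en-1-yl (2E)-3-[3,4-bis(tert-butyldimethylsilyloxy)phenyl]prop-2-enoate
Conditions: N,N'-diisopropylcarbodiimide (1.5 equiv), 4-(dimethylamino)pyridine (0.2 equiv), CH2Cl2, 0 → 23 °C
Reagents that add atoms: none
Why: Carbodiimide activation of acid 21 and acyl transfer through the acylpyridinium ion (Steglich esterification) acylate the secondary allylic alcohol at oxygen, so the carbinol configuration is retained, and the masked phenols cannot compete.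

Step 12
Reactants: 22 (1S,5S)-2,5-dimethyl-5-[(1S)-1-methyl-2-methylidenecyclopentyl]cyclohex-2-en-1-yl (2E)-3-[3,4-bis(tert-butyldimethylsilyloxy)phenyl]prop-2-enoate
Product: 23 (1S,5S)-2,5-dimethyl-5-[(1S)-1-methyl-2-methylidenecyclopentyl]cyclohex-2-en-1-yl (2E)-3-(3,4-dihydroxyphenyl)prop-2-enoate
Conditions: HF·pyridine, pyridine, THF, 0 °C
Reagents that add atoms: none
Why: Hydrogen fluoride buffered by pyridine cleaves the two aryl silyl ethers (desilylation) under conditions too mild to hydrolyse the cinnamate ester or to isomerise the exocyclic alkene.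

Compound list
1 | methyl 3-methoxy-4-methylbenzoate | COC(=O)c1ccc(C)c(OC)c1 | starting material
2 | potassium ester dienolate of methyl 3-methoxy-4-methyl-1,4-dihydrobenzoate | [K+].COC([O-])=C1C=CC(C)C(OC)=C1 | intermediate (not isolated)
3 | methyl 3-methoxy-1,4-dimethylcyclohexa-2,5-diene-1-carboxylate (racemic, both relative configurations) | COC(=O)C1(C)C=CC(C)C(OC)=C1 | intermediate
4 | methyl 1,4-dimethyl-5-oxocyclohex-2-ene-1-carboxylate (unconjugated enone) | COC(=O)C1(C)C=CC(C)C(=O)C1 | intermediate (not isolated)
5 | methyl 1,4-dimethyl-5-oxocyclohex-3-ene-1-carboxylate (racemic) | COC(=O)C1(C)CC=C(C)C(=O)C1 | intermediate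
6 | methyl (1S,5S)-5-hydroxy-1,4-dimethylcyclohex-3-ene-1-carboxylate (hydroxyl cis to the ester) | COC(=O)[C@@]1(C)CC=C(C)[C@@H](O)C1 | intermediate (not isolated)
7 | (1S,5S)-1,4-dimethyl-6-oxabicyclo[3.2.1]oct-3-en-7-one | O=C2[C@@]1(C)CC=C(C)[C@@H](O2)C1 | intermediate
8 | lithium (1S,5S)-1,4,7-trimethyl-6-oxabicyclo[3.2.1]oct-3-en-7-olate (lactolate, both configurations at the lactol carbon) | [Li+].[O-]C2(C)[C@@]1(C)CC=C(C)[C@@H](O2)C1 | intermediate (not isolated)
9 | 1-[(1S,5S)-5-hydroxy-1,4-dimethylcyclohex-3-en-1-yl]ethan-1-one (open form of the lactol) | CC(=O)[C@@]1(C)CC=C(C)[C@@H](O)C1 | intermediate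
10 | 1-[(1S,5S)-5-{[tert-butyl(dimethyl)silyl]oxy}-1,4-dimethylcyclohex-3-en-1-yl]ethan-1-one | CC(=O)[C@@]1(C)CC=C(C)[C@@H](O[Si](C)(C)C(C)(C)C)C1 | intermediate
11 | 2-bromo-3-(trimethylsilyl)prop-1-ene | C=C(Br)C[Si](C)(C)C | starting material
12 | [3-(trimethylsilyl)prop-1-en-2-yl]lithium | [Li]C(=C)C[Si](C)(C)C | intermediate (not isolated)
13 | lithium 2-[(1S,5S)-5-{[tert-butyl(dimethyl)silyl]oxy}-1,4-dimethylcyclohex-3-en-1-yl]-3-[(trimethylsilyl)methyl]but-3-en-2-olate (both carbinol epimers) | [Li+].[O-]C(C)(C(=C)C[Si](C)(C)C)[C@@]1(C)CC=C(C)[C@@H](O[Si](C)(C)C(C)(C)C)C1 | intermediate (not isolated)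
14 | 2-[(1S,5S)-5-{[tert-butyl(dimethyl)silyl]oxy}-1,4-dimethylcyclohex-3-en-1-yl]-3-[(trimethylsilyl)methyl]but-3-en-2-yl methyl carbonate (both carbinol epimers) | COC(=O)OC(C)(C(=C)C[Si](C)(C)C)[C@@]1(C)CC=C(C)[C@@H](O[Si](C)(C)C(C)(C)C)C1 | intermediate
15 | phenyl vinyl sulfone [(ethenesulfonyl)benzene] | C=CS(=O)(=O)c1ccccc1 | starting material
16 | tert-butyl({(1S,5S)-2,5-dimethyl-5-[(1S)-1-methyl-2-methylidene-4-(phenylsulfonyl)cyclopentyl]cyclohex-2-en-1-yl}oxy)dimethylsilane (both epimers at the sulfonyl carbon) | C=C1CC(S(=O)(=O)c2ccccc2)C[C@]1(C)[C@@]1(C)CC=C(C)[C@@H](O[Si](C)(C)C(C)(C)C)C1 | intermediate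
17 | tert-butyl({(1S,5S)-2,5-dimethyl-5-[(1S)-1-methyl-2-methylidenecyclopentyl]cyclohex-2-en-1-yl}oxy)dimethylsilane | C=C1CCC[C@]1(C)[C@@]1(C)CC=C(C)[C@@H](O[Si](C)(C)C(C)(C)C)C1 | intermediate
18 | (1S,5S)-2,5-dimethyl-5-[(1S)-1-methyl-2-methylidenecyclopentyl]cyclohex-2-en-1-ol | C=C1CCC[C@]1(C)[C@@]1(C)CC=C(C)[C@@H](O)C1 | intermediate
19 | caffeic acid [(2E)-3-(3,4-dihydroxyphenyl)prop-2-enoic acid] | OC(=O)/C=C/c1ccc(O)c(O)c1 | starting material
20 | tert-butyldimethylsilyl (2E)-3-[3,4-bis(tert-butyldimethylsilyloxy)phenyl]prop-2-enoate | CC(C)(C)[Si](C)(C)OC(=O)/C=C/c1ccc(O[Si](C)(C)C(C)(C)C)c(O[Si](C)(C)C(C)(C)C)c1 | intermediate (not isolated)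
21 | (2E)-3-[3,4-bis(tert-butyldimethylsilyloxy)phenyl]prop-2-enoic acid | OC(=O)/C=C/c1ccc(O[Si](C)(C)C(C)(C)C)c(O[Si](C)(C)C(C)(C)C)c1 | intermediate
22 | (1S,5S)-2,5-dimethyl-5-[(1S)-1-methyl-2-methylidenecyclopentyl]cyclohex-2-en-1-yl (2E)-3-[3,4-bis(tert-butyldimethylsilyloxy)phenyl]prop-2-enoate | C=C1CCC[C@]1(C)[C@@]1(C)CC=C(C)[C@@H](OC(=O)/C=C/c2ccc(O[Si](C)(C)C(C)(C)C)c(O[Si](C)(C)C(C)(C)C)c2)C1 | intermediate
23 | (1S,5S)-2,5-dimethyl-5-[(1S)-1-methyl-2-methylidenecyclopentyl]cyclohex-2-en-1-yl (2E)-3-(3,4-dihydroxyphenyl)prop-2-enoate | C=C1CCC[C@]1(C)[C@@]1(C)CC=C(C)[C@@H](OC(=O)/C=C/c2ccc(O)c(O)c2)C1 | target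

Total step count: 12
Longest linear sequence: 11 steps (steps 1 to 9, then 11 and 12; step 10 prepares the acid partner)

Steps most likely to fail

1. Step 7 (Proposed new method). What may go wrong: bond formation through a CH2 terminus of the trimethylenemethane complex in place of the crowded substituted terminus, weak facial discrimination at the new quaternary carbon, or β-hydride loss or protonation of the π-allyl species before it meets the sulfone. The fallback uses known chemistry, puts the quaternary carbon under substrate control, and runs from 10 to 18. A van Leusen reductive cyanation of 10 (TosMIC, KOt-Bu, DME/EtOH) should give 2-[(1S,5S)-5-{[tert-butyl(dimethyl)silyl]oxy}-1,4-dimethylcyclohex-3-en-1-yl]propanenitrile F1. Hot aqueous-alcoholic KOH should hydrolyse the nitrile and remove the silyl group to give 2-[(1S,5S)-5-hydroxy-1,4-dimethylcyclohex-3-en-1-yl]propanoic acid F2, which a carbodiimide closes to the bridged δ-lactone (1S,5S)-4,5,8-trimethyl-2-oxabicyclo[3.3.1]non-7-en-3-one F3. Deprotonation with LiN(i-Pr)2 and alkylation with 1,3-diiodopropane should take place on the enolate face turned away from the three-carbon bridge of the cyclohexene (exo alkylation of a bridged lactone enolate) and give (1S,4R,5S)-4-(3-iodopropyl)-4,5,8-trimethyl-2-oxabicyclo[3.3.1]non-7-en-3-one F4. Iodine–lithium exchange (t-BuLi, −100 °C) with intramolecular acyl substitution at the lactone carbonyl opens the temporary ring to (2R)-2-[(1S,5S)-5-hydroxy-1,4-dimethylcyclohex-3-en-1-yl]-2-methylcyclopentan-1-one F5. Wittig methylenation (Ph3P=CH2 in excess, warm THF) then gives 18.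

2. Step 3. What may go wrong: incomplete reagent control in the reduction of one enantiomer of 5, so that the lactone loses enantiomeric purity, or slow closure of the bridged lactone. The fallback separates the enantiomers before the reduction and runs from 5 to 7. Saponification (LiOH, aqueous THF) should give racemic 1,4-dimethyl-5-oxocyclohex-3-ene-1-carboxylic acid F6. Classical resolution through the diastereomeric salts with (S)-1-phenylethylamine should give (1S)-1,4-dimethyl-5-oxocyclohex-3-ene-1-carboxylic acid F7. Re-esterification (MeI, K2CO3) gives methyl (1S)-1,4-dimethyl-5-oxocyclohex-3-ene-1-carboxylate F8, which is taken through the reduction and lactonisation of step 3; the reduction now only has to be diastereoselective, and the route is rejoined at 7 (through 6).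

3. Step 6. What may go wrong: deprotonation of the hindered methyl ketone by the vinyllithium in place of addition, which returns 10 after work-up. The fallback reverses the order in which the two carbon groups meet the carbonyl carbon and runs from 7 to 14. Vinyllithium 12 (1.05 equiv, −78 °C, cold quench) should open lactone 7 to 1-[(1S,5S)-5-hydroxy-1,4-dimethylcyclohex-3-en-1-yl]-2-[(trimethylsilyl)methyl]prop-2-en-1-one F9. Silylation (TBSCl, imidazole) gives 1-[(1S,5S)-5-{[tert-butyl(dimethyl)silyl]oxy}-1,4-dimethylcyclohex-3-en-1-yl]-2-[(trimethylsilyl)methyl]prop-2-en-1-one F10, a ketone with no α-hydrogen. Methyllithium with CeCl3 should add 1,2 to it and give alkoxide 13, which is acylated in the flask with methyl chloroformate to 14.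

Further compounds
F1 | step 7 | 2-[(1S,5S)-5-{[tert-butyl(dimethyl)silyl]oxy}-1,4-dimethylcyclohex-3-en-1-yl]propanenitrile (both epimers at C2) | CC(C#N)[C@@]1(C)CC=C(C)[C@@H](O[Si](C)(C)C(C)(C)C)C1
F2 | step 7 | 2-[(1S,5S)-5-hydroxy-1,4-dimethylcyclohex-3-en-1-yl]propanoic acid (both epimers at C2) | CC(C(=O)O)[C@@]1(C)CC=C(C)[C@@H](O)C1
F3 | step 7 | (1S,5S)-4,5,8-trimethyl-2-oxabicyclo[3.3.1]non-7-en-3-one (both epimers at C4) | O=C2C(C)[C@@]1(C)CC=C(C)[C@@H](O2)C1
F4 | step 7 | (1S,4R,5S)-4-(3-iodopropyl)-4,5,8-trimethyl-2-oxabicyclo[3.3.1]non-7-en-3-one | O=C2[C@](C)(CCCI)[C@@]1(C)CC=C(C)[C@@H](O2)C1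
F5 | step 7 | (2R)-2-[(1S,5S)-5-hydroxy-1,4-dimethylcyclohex-3-en-1-yl]-2-methylcyclopentan-1-one | O=C1CCC[C@]1(C)[C@@]1(C)CC=C(C)[C@@H](O)C1
F6 | step 3 | 1,4-dimethyl-5-oxocyclohex-3-ene-1-carboxylic acid (racemic) | OC(=O)C1(C)CC=C(C)C(=O)C1
F7 | step 3 | (1S)-1,4-dimethyl-5-oxocyclohex-3-ene-1-carboxylic acid | OC(=O)[C@@]1(C)CC=C(C)C(=O)C1
F8 | step 3 | methyl (1S)-1,4-dimethyl-5-oxocyclohex-3-ene-1-carboxylate | COC(=O)[C@@]1(C)CC=C(C)C(=O)C1
F9 | step 6 | 1-[(1S,5S)-5-hydroxy-1,4-dimethylcyclohex-3-en-1-yl]-2-[(trimethylsilyl)methyl]prop-2-en-1-one | C=C(C[Si](C)(C)C)C(=O)[C@@]1(C)CC=C(C)[C@@H](O)C1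
F10 | step 6 | 1-[(1S,5S)-5-{[tert-butyl(dimethyl)silyl]oxy}-1,4-dimethylcyclohex-3-en-1-yl]-2-[(trimethylsilyl)methyl]prop-2-en-1-one | C=C(C[Si](C)(C)C)C(=O)[C@@]1(C)CC=C(C)[C@@H](O[Si](C)(C)C(C)(C)C)C1
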